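At late times Thursday's run stood still: its substrate read 39.2% at 15.0 h and 39.3% at 20.0 h, a step inside the scatter. So I took the reagent for the limiting reagent and began to count what it could pay for.

| flask | substrate | partner | reagent | remark | time |
|---|---|---|---|---|---|
| Thursday's | 0.050 M (fed, over 40 min) | 0.025 M | 0.055 M | run made earlier |  |
| Tuesday's | 0.050 M (fed, over 40 min) | 0.10 M | 0.055 M | run made earlier |  |
| Saturday's | 0.10 M (fed, over 40 min) | 0.050 M | 0.055 M | run made earlier |  |
| flask | 0.050 M (fed, over 40 min) | 0.0500 M | 0.0550 M |  | 15 h |

| run | time / h | substrate / % | target / % | open intermediate / % |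
|---|---|---|---|---|
| Thursday's | 3.00 | 40.6 | 12.2 | 46.8 |
| Thursday's | 6.00 | 38.7 | 12.0 | 49.7 |
| Thursday's | 10.0 | 38.9 | 11.5 | 48.5 |
| Thursday's | 12.0 | 38.7 | 12.3 | 48.9 |
| Thursday's | 15.0 | 39.2 | 11.9 | 49.3 |
| Thursday's | 20.0 | 39.3 | 11.8 | 49.9 |
| Tuesday's | 1.33 | 94.7 | 2.8 | 1.8 |
| Tuesday's | 2.50 | 94.2 | 2.8 | 3.7 |
| Tuesday's | 4.00 | 94.2 | 2.8 | 1.8 |
| Tuesday's | 6.00 | 94.1 | 3.0 | 2.6 |
| Tuesday's | 10.0 | 94.5 | 4.0 | 1.8 |
| Tuesday's | 20.0 | 95.7 | 3.1 | 2.1 |
| Saturday's | 1.50 | 83.1 | 6.3 | 10.4 |
| Saturday's | 5.00 | 83.4 | 5.9 | 9.4 |
| Saturday's | 8.00 | 83.4 | 5.7 | 10.5 |
| Saturday's | 12.0 | 84.5 | 6.3 | 11.1 |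
| Saturday's | 20.0 | 83.8 | 6.4 | 9.8 |

(scatter of a reading: 0.5 percentage points)

- the reaction counts as stopped when no species that holds the substrate changes by six tenths of a point or more over the second half of the time

* the state of affairs at 15 h: stopped, and by what, or still going (it is still moving / all of the substrate has reacted / the partner has run out first / the reagent has run out first)
* share of the substrate used up at 15 h
* target at 15 h, in percent of the substrate charged
* open intermediate at 15 h, in percent of the substrate charged

My bench rule was a budget: each reagent goes to one substrate or one partner. If the partner takes its whole charge, the reagent over and above that charge, per substrate charged, comes to 10.0% in the flask. I call this the surplus share Z. For Thursday's run Z is 60.0%, and the run read 60.7% of its substrate used.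

But Saturday's run has Z of 5.00% and read 16.2% used, more than its surplus. I looked for the border in the ratio of partner to reagent: it is 0.455 on Thursday's run, but 0.909 on Saturday's and in the flask, though substrate and partner both differ between those two runs. At the higher ratio, I reasoned, the partner keeps a remainder, and the substrate takes that much beyond Z.

So Z was my floor for the flask. For a ceiling I took Saturday's uptake of 0.0162 M: the flask has the same partner and reagent and half the substrate, so I expected no greater uptake, which is 32.4% of its charge. I committed to a conversion between 10.0% and 32.4%.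

The forecast gave one figure inside that range, by its own road. Its call on the end was: the reagent has run out first. It gave 18.5% converted, 7.5% target and 11% open intermediate, on this ground: “If the substrate competes only weakly, its fractional conversion depends mainly on partner and reagent”.

The end of the flask was this: the reagent has run out first, with 0% of its charge left. The flask gave 25.7% converted, 10.6% target and 15.2% open intermediate.

    second intermediate → side product (k = 2.70 × 10⁻⁴ s⁻¹)
    reagent + partner → second intermediate (k = 0.0330 M⁻¹ s⁻¹)
    substrate + reagent → open intermediate (k = 0.0130 M⁻¹ s⁻¹)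
    2 second intermediate → homo product (k = 0.0580 M⁻¹ s⁻¹)
    open intermediate + second intermediate → target (k = 0.0460 M⁻¹ s⁻¹)

The flask's conversion stood 7.2 percentage points above the forecast and 16 points above Z. At 15.0 h the partner in the flask stood at 16% of its charge. The flask's substrate taken beyond Z was 0.00787 M, against 0.00787 M of partner remaining. With 0.013 M of partner instead, the ratio to reagent is 0.236 and Z is 84.0%. That neighbouring flask reached 84.0% converted, with 0.152% of its partner left.

All runs stem from a simulated flask with made-up constants, and the scatter is random.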